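**Plan**

- Retrosynthetic cuts, in order: (a) three benzyl ethers and the 5‑O‑methyl ether; (b) in the methoxylated flavone the bonds O1–C8a, C4a–C4 and O1–C2, giving 3,5‑dimethoxybenzyne and an arylpropiolic acid; (c) the C–CO2H bond and the alkyne, back to an aldehyde; (d) the diaryl ether C–O bond (SNAr on 4‑fluorobenzaldehyde); (e) the C8–O bond of apigenin.
- Feature used: in the methoxyflavone, C8a bears O1, the adjacent C4a bears the C4 carbonyl, and C5 on the other side of C4a bears oxygen. This contiguous O/acyl/O pattern is what a 3‑alkoxybenzyne gives when an O‑nucleophile enters distal to the alkoxy group and the acyl carbon lands on the proximal carbon.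
- Forward order: apigenin supplies one flavone ready‑made; it is benzylated, hydroxylated at C8, O‑arylated and carried to a propiolic acid. The aryne precursor comes in three steps from 3,5‑dimethoxyphenol. The only ring built is the second pyranone, in step 9.
- Stereochemistry: the target has no stereocentre and no stereogenic double bond, so nothing has to be set.
- End game: one Lewis‑acid step removes the benzyl groups and the chelated 5‑O‑methyl group and keeps the 7‑O‑methyl group.

Key step: step 9

Remark on the chemistry: the 5‑oxygen of the new flavone is carried as a methyl ether, so that a phenol with two equivalent ortho positions can serve as the aryne source. Its removal relies on the known preference of BCl3 for a methoxy group peri to the C4 carbonyl over the 7‑methoxy group.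

**Route**

Step 1
Reactants: 1 3,5-dimethoxyphenol
Product: 2 3,5-dimethoxyphenyl N-isopropylcarbamate
Conditions: i-PrNCO, Et3N (cat.), CH2Cl2, rt
Reagents that add atoms: isopropyl isocyanate, CC(C)N=C=O
Why: Base-catalysed addition of the phenol O–H across the isocyanate (carbamoylation) should be clean and gives an N–H carbamate that later directs metalation and can be removed under mild base.

Step 2
Reactants: 2 3,5-dimethoxyphenyl N-isopropylcarbamate
Product: 6 3,5-dimethoxy-2-(trimethylsilyl)phenyl N-isopropylcarbamate, via N-TBS carbamate 3 (not isolated), via ortho-lithiated N-TBS carbamate 4 (not isolated), via N-TBS ortho-TMS carbamate 5 (not isolated)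
Conditions: TBSOTf, TMEDA, Et2O, 0 °C → rt; n-BuLi, TMEDA, −78 °C; TMSCl, −78 °C → rt; then aq. NaHSO4, 0 °C
Reagents that add atoms: chlorotrimethylsilane, C[Si](C)(C)Cl
Why: Directed ortho-metalation of an aryl carbamate with in-situ N-silylation should be single-site, because the two positions ortho to the carbamate are equivalent and each is also flanked by a methoxy group, so they outcompete C4 between the two methoxy groups; TMSCl traps the aryllithium and the N–Si bond is lost on aqueous work-up.

Step 3
Reactants: 6 3,5-dimethoxy-2-(trimethylsilyl)phenyl N-isopropylcarbamate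
Product: 8 3,5-dimethoxy-2-(trimethylsilyl)phenyl trifluoromethanesulfonate, via 3,5-dimethoxy-2-(trimethylsilyl)phenol 7 (not isolated)
Conditions: DBU, Et2NH, MeCN, 40 °C; then PhNTf2, rt
Reagents that add atoms: N-phenylbis(trifluoromethanesulfonimide), O=S(=O)(N(c1ccccc1)S(=O)(=O)C(F)(F)F)C(F)(F)F
Why: DBU triggers E1cB loss of isopropyl isocyanate from the N–H carbamate (scavenged by Et2NH as the urea) and the phenoxide is O-triflated in the same flask, a non-acidic sequence that should spare the electron-rich aryl–silicon bond and deliver the o-silylaryl triflate aryne precursor.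

Step 4
Reactants: 9 apigenin
Product: 10 7,4'-di-O-benzylapigenin (7-(benzyloxy)-2-[4-(benzyloxy)phenyl]-5-hydroxy-4H-chromen-4-one)
Conditions: BnBr (2.2 equiv), K2CO3, DMF, rt
Reagents that add atoms: benzyl bromide, BrCc1ccccc1
Why: Williamson etherification; the 5-OH is hydrogen-bonded to the C4 carbonyl and is expected to stay free under these mild conditions, so only the 7- and 4'-hydroxyls are benzylated.

Step 5
Reactants: 10 7,4'-di-O-benzylapigenin
Product: 12 7-(benzyloxy)-2-[4-(benzyloxy)phenyl]-5,8-dihydroxy-4H-chromen-4-one, via 8-sulfate potassium salt 11 (not isolated)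
Conditions: K2S2O8, aq. KOH, pyridine, 0 °C → rt; then aq. HCl, Na2SO3, 80 °C
Reagents that add atoms: potassium peroxodisulfate, [K+].[K+].[O-]S(=O)(=O)OOS(=O)(=O)[O-]
Why: Elbs persulfate oxidation: the 5-phenoxide attacks peroxodisulfate through its para carbon C8, and acid hydrolysis of the aryl sulfate should give the 5,8-dihydroxyflavone, as is established for 5-hydroxy-7-alkoxyflavones.

Step 6
Reactants: 12 7-(benzyloxy)-2-[4-(benzyloxy)phenyl]-5,8-dihydroxy-4H-chromen-4-one; 13 4-fluorobenzaldehyde
Product: 15 4-{[5,7-bis(benzyloxy)-2-[4-(benzyloxy)phenyl]-4-oxo-4H-chromen-8-yl]oxy}benzaldehyde, via 5-hydroxy diaryl ether aldehyde 14 (not isolated)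
Conditions: K2CO3, degassed DMF, Ar, 90 °C; then BnBr, 70 °C
Reagents that add atoms: benzyl bromide, BrCc1ccccc1
Why: Nucleophilic aromatic substitution (SNAr) of the free, non-chelated 8-phenoxide on the formyl-activated aryl fluoride should form the diaryl ether selectively, and the remaining chelated 5-OH is then benzylated in the same flask by Williamson etherification under more forcing conditions.

Step 7
Reactants: 15 4-{[5,7-bis(benzyloxy)-2-[4-(benzyloxy)phenyl]-4-oxo-4H-chromen-8-yl]oxy}benzaldehyde
Product: 16 5,7-bis(benzyloxy)-2-[4-(benzyloxy)phenyl]-8-(4-ethynylphenoxy)-4H-chromen-4-one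
Conditions: dimethyl (1-diazo-2-oxopropyl)phosphonate, K2CO3, MeOH/THF, rt
Reagents that add atoms: Ohira–Bestmann reagent, CC(=O)C(=[N+]=[N-])P(=O)(OC)OC
Why: Seyferth–Gilbert homologation in its Ohira–Bestmann form converts the aldehyde into the terminal alkyne under carbonate/methanol conditions that should leave both chromone carbonyls untouched, which organolithium-based alkyne syntheses would not.

Step 8
Reactants: 16 5,7-bis(benzyloxy)-2-[4-(benzyloxy)phenyl]-8-(4-ethynylphenoxy)-4H-chromen-4-one
Product: 17 3-(4-{[5,7-bis(benzyloxy)-2-[4-(benzyloxy)phenyl]-4-oxo-4H-chromen-8-yl]oxy}phenyl)propiolic acid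
Conditions: AgI (cat.), Cs2CO3, CO2 (1 atm), DMF, 50 °C; then aq. HCl, 0 °C
Reagents that add atoms: carbon dioxide, O=C=O
Why: Silver-catalysed C–H carboxylation of a terminal arylacetylene with CO2 and Cs2CO3 (via the silver acetylide) should give the arylpropiolic acid without any strong base or nucleophile that could attack the flavone.

Step 9
Reactants: 8 3,5-dimethoxy-2-(trimethylsilyl)phenyl trifluoromethanesulfonate; 17 3-(4-{[5,7-bis(benzyloxy)-2-[4-(benzyloxy)phenyl]-4-oxo-4H-chromen-8-yl]oxy}phenyl)propiolic acid
Product: 20 5,7-bis(benzyloxy)-2-[4-(benzyloxy)phenyl]-8-[4-(5,7-dimethoxy-4-oxo-4H-chromen-2-yl)phenoxy]-4H-chromen-4-one, via 3,5-dimethoxybenzyne 18 (not isolated), via o-hydroxyaryl ynone cesium phenoxide 19 (not isolated)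
Conditions: CsF (4 equiv), THF, 100 °C (sealed tube), 8 (1.5 equiv) added in portions; then Et2NH, 50 °C
Reagents that add atoms: none
Why: Proposed new method: fluoride unmasks 3,5-dimethoxybenzyne 18 from 8 while CsF turns 17 into its cesium carboxylate; the carboxylate oxygen adds to the aryne, the resulting ortho aryl anion attacks the ester carbonyl through a four-membered benzoxete alkoxide that opens to the o-acyl phenoxide 19 (net insertion into the acyl C–O bond), and the phenoxide then adds to the β-carbon of the aryl ynone and the allenolate is protonated at C3. The closest known reactions are the CsF/THF insertion of arynes into the C–O bond of carboxylic acids to give o-hydroxyaryl ketones, the aryne–salicylate xanthone annulation and the cyclisation of o-hydroxyaryl ynones to flavones; their merger in one flask with a propiolic acid is the new element. The one ring formed, the pyranone of the methoxylated flavone, closes 6-endo-dig, which the aprotic medium, the poorly solvated cesium phenoxide and the aryl-conjugated β-carbon favour over 5-exo-dig aurone formation, and the late charge of Et2NH should funnel any uncyclised ynone through its β-enaminone, which can close only to the six-membered ring. No stereocentre is created. The step needs the oxygen to enter at the aryne carbon that becomes C8a, and the 3-methoxy group secures this by polarising the aryne so that the nucleophile adds at the distal carbon and the charge develops at the carbon next to OMe, which becomes C4a with the 5-oxygen beside it. It also needs acyl transfer to outrun protonation of the aryl anion, for which THF (no acidic C–H), high temperature and slow aryne release are chosen, while the linear alkyne keeps the anion from reaching the β-carbon so that only the carbonyl is attacked.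

Step 10
Reactants: 20 5,7-bis(benzyloxy)-2-[4-(benzyloxy)phenyl]-8-[4-(5,7-dimethoxy-4-oxo-4H-chromen-2-yl)phenoxy]-4H-chromen-4-one
Product: 21 5,7-dihydroxy-8-[4-(5-hydroxy-7-methoxy-4-oxo-4H-chromen-2-yl)phenoxy]-2-(4-hydroxyphenyl)-4H-chromen-4-one (CNP0424791.0)
Conditions: BCl3, C6HMe5, CH2Cl2, −78 °C → rt; then MeOH, aq. HCl
Reagents that add atoms: none
Why: Lewis-acid ether cleavage: BCl3 with pentamethylbenzene as benzyl-cation scavenger should remove the three aryl benzyl ethers at low temperature and, on warming, the 5-methoxy group that chelates boron together with the C4 carbonyl, whereas the unchelated 7-methoxy group and the diaryl ether are expected to survive.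

**Compound list**

1 | 3,5-dimethoxyphenol | COc1cc(O)cc(OC)c1 | starting material
2 | 3,5-dimethoxyphenyl N-isopropylcarbamate | COc1cc(OC)cc(OC(=O)NC(C)C)c1 | intermediate
3 | 3,5-dimethoxyphenyl N-(tert-butyldimethylsilyl)-N-isopropylcarbamate (not isolated) | COc1cc(OC)cc(OC(=O)N(C(C)C)[Si](C)(C)C(C)(C)C)c1 | intermediate
4 | 2-lithio-3,5-dimethoxyphenyl N-(tert-butyldimethylsilyl)-N-isopropylcarbamate (not isolated) | COc1cc(OC)c([Li])c(OC(=O)N(C(C)C)[Si](C)(C)C(C)(C)C)c1 | intermediate
5 | 3,5-dimethoxy-2-(trimethylsilyl)phenyl N-(tert-butyldimethylsilyl)-N-isopropylcarbamate (not isolated) | COc1cc(OC)c([Si](C)(C)C)c(OC(=O)N(C(C)C)[Si](C)(C)C(C)(C)C)c1 | intermediate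
6 | 3,5-dimethoxy-2-(trimethylsilyl)phenyl N-isopropylcarbamate | COc1cc(OC)c([Si](C)(C)C)c(OC(=O)NC(C)C)c1 | intermediate
7 | 3,5-dimethoxy-2-(trimethylsilyl)phenol (present as its DBU-H+ phenoxide, not isolated) | COc1cc(O)c([Si](C)(C)C)c(OC)c1 | intermediate
8 | 3,5-dimethoxy-2-(trimethylsilyl)phenyl trifluoromethanesulfonate | COc1cc(OC)c([Si](C)(C)C)c(OS(=O)(=O)C(F)(F)F)c1 | intermediate
9 | apigenin | O=c1cc(-c2ccc(O)cc2)oc2cc(O)cc(O)c12 | starting material
10 | 7,4'-di-O-benzylapigenin | O=c1cc(-c2ccc(OCc3ccccc3)cc2)oc2cc(OCc3ccccc3)cc(O)c12 | intermediate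
11 | potassium 7-(benzyloxy)-2-[4-(benzyloxy)phenyl]-5-hydroxy-4-oxo-4H-chromen-8-yl sulfate (not isolated) | O=c1cc(-c2ccc(OCc3ccccc3)cc2)oc2c(OS(=O)(=O)[O-])c(OCc3ccccc3)cc(O)c12.[K+] | intermediate
12 | 7-(benzyloxy)-2-[4-(benzyloxy)phenyl]-5,8-dihydroxy-4H-chromen-4-one | O=c1cc(-c2ccc(OCc3ccccc3)cc2)oc2c(O)c(OCc3ccccc3)cc(O)c12 | intermediate
13 | 4-fluorobenzaldehyde | O=Cc1ccc(F)cc1 | starting material
14 | 4-{[7-(benzyloxy)-2-[4-(benzyloxy)phenyl]-5-hydroxy-4-oxo-4H-chromen-8-yl]oxy}benzaldehyde (not isolated) | O=Cc1ccc(Oc2c(OCc3ccccc3)cc(O)c3c(=O)cc(-c4ccc(OCc5ccccc5)cc4)oc23)cc1 | intermediate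
15 | 4-{[5,7-bis(benzyloxy)-2-[4-(benzyloxy)phenyl]-4-oxo-4H-chromen-8-yl]oxy}benzaldehyde | O=Cc1ccc(Oc2c(OCc3ccccc3)cc(OCc3ccccc3)c3c(=O)cc(-c4ccc(OCc5ccccc5)cc4)oc23)cc1 | intermediate
16 | 5,7-bis(benzyloxy)-2-[4-(benzyloxy)phenyl]-8-(4-ethynylphenoxy)-4H-chromen-4-one | C#Cc1ccc(Oc2c(OCc3ccccc3)cc(OCc3ccccc3)c3c(=O)cc(-c4ccc(OCc5ccccc5)cc4)oc23)cc1 | intermediate
17 | 3-(4-{[5,7-bis(benzyloxy)-2-[4-(benzyloxy)phenyl]-4-oxo-4H-chromen-8-yl]oxy}phenyl)propiolic acid | OC(=O)C#Cc1ccc(Oc2c(OCc3ccccc3)cc(OCc3ccccc3)c3c(=O)cc(-c4ccc(OCc5ccccc5)cc4)oc23)cc1 | intermediate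
18 | 3,5-dimethoxybenzyne (not isolated) | COC1=CC(OC)=CC#C1 | intermediate
19 | cesium 2-[3-(4-{[5,7-bis(benzyloxy)-2-[4-(benzyloxy)phenyl]-4-oxo-4H-chromen-8-yl]oxy}phenyl)propioloyl]-3,5-dimethoxyphenoxide (not isolated) | COc1cc([O-])c(C(=O)C#Cc2ccc(Oc3c(OCc4ccccc4)cc(OCc4ccccc4)c4c(=O)cc(-c5ccc(OCc6ccccc6)cc5)oc34)cc2)c(OC)c1.[Cs+] | intermediate
20 | 5,7-bis(benzyloxy)-2-[4-(benzyloxy)phenyl]-8-[4-(5,7-dimethoxy-4-oxo-4H-chromen-2-yl)phenoxy]-4H-chromen-4-one | COc1cc(OC)c2c(=O)cc(-c3ccc(Oc4c(OCc5ccccc5)cc(OCc5ccccc5)c5c(=O)cc(-c6ccc(OCc7ccccc7)cc6)oc45)cc3)oc2c1 | intermediate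
21 | 5,7-dihydroxy-8-[4-(5-hydroxy-7-methoxy-4-oxo-4H-chromen-2-yl)phenoxy]-2-(4-hydroxyphenyl)-4H-chromen-4-one (CNP0424791.0) | COc1cc(O)c2c(=O)cc(-c3ccc(Oc4c(O)cc(O)c5c(=O)cc(-c6ccc(O)cc6)oc45)cc3)oc2c1 | target

**Step count**

Total: 10 steps. Longest linear sequence: 7 steps (steps 4–10, from apigenin); the aryne branch (steps 1–3) joins at step 9.

**Steps most likely to fail**

Step 9. The ortho aryl anion may be protonated before it transfers the acyl group, which would stop at simple O-arylation of the acid. The arylpropiolate may also decarboxylate at the temperature needed, the intermediate phenoxide may be arylated by a second aryne, or part of the ynone may close 5-exo. The fallback uses classical flavone chemistry. It sets out from aldehyde 15, which is condensed with commercial 2'-hydroxy-4',6'-dimethoxyacetophenone in a Claisen–Schmidt reaction (KOH, EtOH/THF, rt) to give the (E)-2'-hydroxy-4',6'-dimethoxychalcone F1. Oxidative cyclisation of this chalcone with catalytic iodine in DMSO at 120 °C should then give the flavone, and the route is rejoined at 20. Steps 1–3, 7 and 8 would then not be needed.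

Step 5. Elbs oxidations typically stop at low conversion. In addition the hydroquinone product may be oxidised further to the quinone in the alkaline medium, and a benzyl ether may be lost during the acidic sulfate hydrolysis. The fallback replaces oxidation by halogenation and copper-catalysed C–O coupling. It sets out from 10, which is benzylated at the 5-OH (BnBr, K2CO3, DMF, 80 °C) to tri-O-benzylapigenin F2. Electrophilic iodination (NIS, cat. TFA, MeCN) should then take place at C8 to give 8-iodo-tri-O-benzylapigenin F3. An Ullmann-type etherification of this iodide with 4-hydroxybenzaldehyde (CuI, picolinic acid, K3PO4, DMSO, 90 °C) returns to the route at 15, bypassing steps 5 and 6.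

Step 10. The benzyl cations released by BCl3 may alkylate the electron-rich phloroglucinol-type rings if scavenging is incomplete. Boron chelates of the partly deprotected material may also precipitate and leave benzyl or 5-O-methyl groups in place. The fallback separates the two tasks. It sets out from 20, which is debenzylated by hydrogenolysis (H2, Pd/C, THF/MeOH, rt), a process that generates no cations, to give the 5,7-dimethoxy triphenol F4. Only the chelated 5-O-methyl group then remains to be cleaved with BCl3 (CH2Cl2, 0 °C → rt), and the route is rejoined at 21.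

**Further compounds**

F1 | step 9 | (E)-2'-hydroxy-4',6'-dimethoxychalcone carrying the tri-O-benzylapigenin-8-yloxy group at C4 | COc1cc(O)c(C(=O)/C=C/c2ccc(Oc3c(OCc4ccccc4)cc(OCc4ccccc4)c4c(=O)cc(-c5ccc(OCc6ccccc6)cc5)oc34)cc2)c(OC)c1
F2 | step 5 | 5,7,4'-tri-O-benzylapigenin | O=c1cc(-c2ccc(OCc3ccccc3)cc2)oc2cc(OCc3ccccc3)cc(OCc3ccccc3)c12
F3 | step 5 | 8-iodo-5,7,4'-tri-O-benzylapigenin | O=c1cc(-c2ccc(OCc3ccccc3)cc2)oc2c(I)c(OCc3ccccc3)cc(OCc3ccccc3)c12
F4 | step 10 | 5,7-dihydroxy-8-[4-(5,7-dimethoxy-4-oxo-4H-chromen-2-yl)phenoxy]-2-(4-hydroxyphenyl)-4H-chromen-4-one | COc1cc(OC)c2c(=O)cc(-c3ccc(Oc4c(O)cc(O)c5c(=O)cc(-c6ccc(O)cc6)oc45)cc3)oc2c1
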